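- Take the L column of the green run first, where Z stands at 6.00 equivalents to L.

| flask | L | Z | remark | time |
|---|---|---|---|---|
| green | 2 mM | 12 mM | run made earlier |  |
| ochre | 2 mM | 11 mM | run made earlier |  |
| alpha | 2.0 mM | 15.0 mM |  | 0.80 min |
| zeta | 2.0 mM | 10.0 mM |  | 2.5 min |

| run | time / min | E / % | L / % |
|---|---|---|---|
| green | 0.200 | 12 | 65 |
| green | 0.500 | 41 | 47 |
| green | 1.00 | 61 | 30 |
| green | 2.50 | 87 | 13 |
| ochre | 0.200 | 11 | 66 |
| ochre | 0.500 | 36 | 46 |
| ochre | 1.00 | 58 | 31 |
| ochre | 2.50 | 85 | 16 |

(standard deviation of a reading: 2 percentage points)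

- which one finishes higher in amount of E, in percent of the L charged ("neither" within 2 percentage points) (alpha / zeta / neither)
- amount of E at the end, in percent of the L charged, alpha
- amount of E at the end, in percent of the L charged, zeta

- what is said of Q includes G
- G is a solid; its amount is given per volume of the solution
- the numbers in the tables scatter by 2 percentage points (one standard deviation)
- steps that have been proposed: L + Z -> X + Q; X -> E; G <-> Q; 2 Z -> J

- The contradiction: that excess leads me to expect a pseudo-first-order decay with one constant, yet the green run gives an apparent constant of 2.15 min⁻¹ up to its first reading and 0.557 min⁻¹ between its last two.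
- I look to Z for the order of the rate. If the proposed step of two Z to J consumes Z, Z falls hyperbolically, and a rate proportional to Z times L can then make L look second order.
- So I test R, the ratio of L charged to L left. In the green run, (R − 1)/t is 2.69 min⁻¹ at the first reading and 2.68 min⁻¹ at the last, so the two ends of the run nearly coincide.
- I write R = 1 + κ·Zc·t, with Zc the charged Z and t the time. The last readings give 3.72 M⁻¹ s⁻¹ in green and 3.18 M⁻¹ s⁻¹ in ochre, so I carry the mean, the decay clock κ = 3.45 M⁻¹ s⁻¹.
- My reckoning puts L at 28.7 % in alpha and 16.2 % in zeta. I take X as a rough steady state, κ·Zc·L² over a constant of 2.24 min⁻¹, read from the missing L at the one-minute readings. That gives X 11.4 % in alpha and 2.43 % in zeta, so E is 59.9 % in alpha and 81.4 % in zeta.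
- The forecast gives 59 % for alpha and 83 % for zeta, slightly apart from mine, and names zeta: “The extra time outweighs the extra Z”.
- The flask gives E 60.8 % in alpha and 81.0 % in zeta, so zeta finishes higher.

    L + Z → X + Q (k = 3.70 M⁻¹ s⁻¹)
    X → E (k = 0.0680 s⁻¹)
    G ⇌ Q, rate k3*(cs3 - [Q]) while solid is left; crystals form when [Q] > cs3 (solubility = 0.410 mM, k = 1.00 s⁻¹)
    2 Z → J (k = 1.70 M⁻¹ s⁻¹)

- Alpha holds L 28 % at its end, where κ gave 28.7 %. The main reason for alpha's gap to zeta is its shorter time: with that difference taken away, alpha gives E 87.2 % instead of 60.8 %. For a further flask, alpha with 6.0 mM of Z, κ gives L 50.2 %, and that flask holds 51.0 %.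

The runs are calculated with constants of no real substance; noise was put on by code.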